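**Remarks**

Atom labels: the cage is numbered as 4-oxatricyclo[4.3.1.0(3,7)]dec-8-en-2-one and these labels are kept for every intermediate. C1 = hydroxylated bridgehead, C2 = ketone, C3 = ether carbon (prenyl), O4, C5 = C(CH3)2, C6 = CH, C7 = oxygenated bridgehead, C8 = carboxyl-bearing alkene carbon, C9 = alkene CH, C10 = CH2. Ring A is the cyclohexenedione.

Assumption: the configurations of the spiro ketal carbon and of the adjacent CH(prenyl) are taken to be the thermodynamically preferred ones, because both centres can equilibrate (reversible oxa-Michael addition, enolisation).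

## Analysis of the target

The target is hexacyclic. A bicyclo[2.2.2]octenone (C1, C2, C3, C7, C8, C9, C10, C6) is bridged by a tetrahydrofuran (C3–O4–C5–C6–C7). The C8 carboxyl and the C7 oxygen are tied into a 1,3-dioxan-4-one whose ketal carbon is a spiro carbon of ring A, a cyclohex-2-ene-1,4-dione fused to a 2,2-dimethyl-2H-pyran. There are six stereocentres: C1, C3, C6 and C7 in the cage, the spiro ketal carbon and the neighbouring CH(prenyl). In the closed cage only C6 is independent; before closure this translates into three relative relationships on one cyclohexane ring (C7–O cis to the C6 side chain, C3–O cis to it, the C1 carbon arm cis to the C7 carbon arm). The two ring-A centres are labile, since the ketal is an O-acyl, O-alkyl ketal next to a ketone and the CH is enolisable. Sensitive groups are this ketal, the enedione (a vinylogous ester), the tertiary alpha-ketol at C1/C2, the two prenyl groups and the chromene alkene. The difficulty lies in four contiguous oxygenated carbons (C7, C3, C2, C1), three of them fully substituted, and in C3, a ring-fusion carbon that cannot become planar. The strategy rests on the only cage alkene, C8=C9, which joins the bridgeheads C7 and C1 and carries the carboxyl on C8 and a hydrogen on C9; it is the retron of a ring-closing metathesis between an acrylate on C7 and a vinyl group on C1, held 1,4-cis on the ring C7–C6–C10–C1–C2–C3 of a 6-oxabicyclo[3.2.1]octanone.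

## Retrosynthetic reasoning

**Spiro ketal.** In 30 the bond between the C7 oxygen and the spiro carbon is cut (oxa-Michael retron), which gives the acyloxyquinone 28 after silyl protection of C1–OH and C7–OH. Cutting the ester C–O bond of 28 gives acid 21 and hydroxyquinone 26. The two labile stereocentres are therefore made last, under equilibrating conditions, and the route becomes convergent. The forward reaction must acylate a vinylogous acid with a hindered acid and then let the freed C7 hydroxyl add 6-exo to a quinone carbon that has no hydrogen, so that aromatisation cannot compete.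

**Quinone half.** In 26 the prenyl C–C bond is cut to give 25, and the methoxy precursor 24 is taken back by a formal [3+3] disconnection of the pyran (one C–C and one C–O bond) to 23, the mono-hydrolysis product of 22. The 2,6-dioxygenation of 22 already matches the oxygens flanking one ring-A carbonyl.

**Prenyl on C3.** Acid 21 comes from tert-butyl ester 19. The C3–prenyl bond is cut only after the cage exists (19 to 18 to 17 to 16), for two reasons. A prenyl or allyl group on C3 lies gauche to the acrylate on C7 and would close a cyclopentene in the metathesis step. And C3 is a bridgehead of the oxabicyclo[3.2.1]octane: a planar enolate (or oxocarbenium ion) there would need O4 in the C2–C3–C7 plane, which the C5–C6 tether forbids. A pyramidal bridgehead radical has no such demand and C3–H is captodative. The forward sequence is therefore radical bromination, allyl transfer and cross-metathesis to the prenyl group.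

**Key disconnection.** In 16 the C8=C9 bond is cut to the acrylate and vinyl arms of 15. This removes the bicyclo[2.2.2]octene and leaves a 6-oxabicyclo[3.2.1]octanone whose substituents can be set by ordinary carbonyl chemistry. The forward reaction must join a 1,1-disubstituted acrylate and a vinyl group that both sit on fully substituted silyloxy carbons.

**Arms of 15.** The acrylate methylene is cut back to the ester CH2 of 12. The silyl group and the C2 ketone are traced to diol 10 through ketol 11. The C1–vinyl bond is cut to the C1 ketone 9. Oxidation state is moved from C1 to C2 so that one ketone at a time is present; the ketone of 9 has one open face.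

**Ether bridge.** The C3–O4 bond of 9 is cut to the epoxy alcohol 8, and the C5–O bond to the isopropenyl group of 7. The epoxide comes from the enone 6 (silyl ether of 5). Epoxide opening delivers the ether and the C2 oxygen in one event and fixes C3 by inversion.

**Carbocycle.** The C6–C5 bond of 5 is cut to the p-quinol 3 and the alkenylboronate 4 (conjugate addition that desymmetrises the dienone). The C7–CH2 bond of 3 is cut to 1 and 2. The C7 carbinol with its two-carbon arm is thus present from the first step and never has to be made on a hindered bridging ketone.

## Alternatives that were turned down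

Alternative 1: The bonds C3–C7 and C2–C1 are cut together, a [4+2] retron. In the forward step a vinyl sulfone bearing an alkoxy group, tethered through O4–C5 to C6, adds across a cyclohexadiene bis(silyl enol ether) (C7=C8–C9=C1) and gives the sulfonyl cage A1. In its favour, one step closes both the tetrahydrofuran and the bicyclo[2.2.2]octene, makes two C–C bonds and relays C1, C3 and C7 from C6 through the tether. On bonds, rings and stereocentres per step it is clearly stronger than the chosen closure. Against it, the diene is a dihydro-hydroquinone that aromatises by oxidation and can shift its double bonds by 1,5-hydrogen migration at cycloaddition temperatures. The dienophile is a push–pull alkene of low reactivity, and the two-atom tether forces a strained transition state. A1 also carries a sulfone at C2 that still has to be turned into the ketone, and C3 still lacks its prenyl group. The chosen strategy offers a stable precursor, the C2 ketone already in place and each stereocentre set in a separate, well-understood addition.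

Alternative 2: The C1–C9 bond is cut. In the forward step the potassium enolate of the C2 ketone (enolised towards a silyloxy-bearing C1–H) is coupled, with Pd2(dba)3 (zerovalent palladium) and a bulky phosphine, to a bromoacrylate arm on C7 whose bromine is cis to C7, giving A2. In its favour, the C1 stereocentre is created in the ring closure with the configuration dictated by the bridge, so no facial control in a separate addition is needed, and a prenyl group is tolerated. On these two points it is stronger. Against it, a fully substituted enolate carbon bearing a silyloxy group must undergo C–C reductive elimination at a future bridgehead; O-alkenylation and silyl migration between the two oxygens of the enediolate compete. A strong base meets a bromoacrylate that can undergo addition–elimination, and a geometrically defined bromoalkene on a quaternary carbon costs extra steps. The prenylated C3 must also already exist, which returns to the C3 problem before the cage is there. The chosen strategy closes the same ring under neutral catalysis from two arms that come from a Grignard addition and a methylenation.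

Alternative 3: The C8–C7 bond is cut. In the forward step an alpha-iodoacrylate arm on C1 (iodine cis to C1) is reduced by CrCl2 (divalent chromium) with catalytic NiCl2 (divalent nickel) and the alkenylchromium adds to the bridging C7 ketone, giving A3. In its favour, the hindered C7 carbinol is formed intramolecularly with its face fixed by the ring, and it arrives as the free alcohol needed for the final ketalisation; here it is stronger than the chosen route, which carries C7–O as a silyl ether. Against it, ketones are poor acceptors for alkenylchromium reagents and this one is flanked by two substituted carbons. An alkenylchromium bearing an ester on the metallated carbon is a weak nucleophile. The substrate needs two differentiated ketones (C2 and C7) and a stereodefined iodoalkene built from an aldehyde on a tertiary silyloxy carbon, and chromium is used in large excess. The chosen strategy needs one catalytic metal, no ketone differentiation and a shorter precursor synthesis.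

Key step: step 10

## Route

Step 1
Reactants: 1 1,4-benzoquinone; 2 tert-butyl acetate
Product: 3 p-quinol tert-butyl ester
Conditions: LDA, THF, −78 °C; 1, −78 °C; aq. NH4Cl
Reagents that add atoms: none
Why: Aldol-type 1,2-addition of the lithium ester enolate to one quinone carbonyl at low temperature gives the p-quinol with the C7 carbinol and its two-carbon arm in place. The tert-butyl ester is chosen because it resists Grignard reagents and lactonisation later and can be cleaved without hydroxide; no stereocentre is formed.

Step 2
Reactants: 3 p-quinol tert-butyl ester; 4 isopropenylboronic acid pinacol ester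
Product: 5 cis-hydroxy isopropenyl enone
Conditions: [Rh(cod)Cl]2 (cat.), (S)-BINAP, K3PO4, dioxane/H2O, 40 °C
Reagents that add atoms: none
Why: Hayashi–Miyaura conjugate addition run as a desymmetrisation of the 4,4-disubstituted cyclohexadienone. The (S)-BINAP–rhodium alkenyl species fixes the configuration at C6 (sense taken by analogy with 2-cyclohexenone), and of the two enone faces it can use, the substrate offers the one carrying the small, coordinating hydroxyl and not the CH2CO2tBu arm, so that C7–OH ends up cis to the isopropenyl group. The mono-adduct is more hindered than the dienone, which limits double addition.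

Step 3
Reactants: 5 cis-hydroxy isopropenyl enone
Product: 6 silyl ether enone
Conditions: TESOTf, 2,6-lutidine, CH2Cl2, −78 → 0 °C
Reagents that add atoms: triethylsilyl trifluoromethanesulfonate, CC[Si](CC)(CC)OS(=O)(=O)C(F)(F)F
Why: Silylation of the tertiary alcohol with the silyl triflate; it blocks retro-aldol cleavage and Payne rearrangement in the next steps and installs the C7 protecting group wanted in the metathesis substrate.

Step 4
Reactants: 6 silyl ether enone
Product: 7 epoxy ketone
Conditions: tBuOOH, DBU, CH2Cl2, 0 °C → rt
Reagents that add atoms: tert-butyl hydroperoxide, CC(C)(C)OO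
Why: Weitz–Scheffer nucleophilic epoxidation. The peroxide anion adds axially to C3 anti to the pseudo-axial silyloxy group on C7 and anti to the isopropenyl group on C6, so the oxirane forms on the face opposite to the future ether bridge and sets C2 and C3.

Step 5
Reactants: 7 epoxy ketone
Product: 9 bicyclic ether hydroxy ketone, via tertiary alcohol 8 (not isolated)
Conditions: Co(acac)2 (cat.), PhSiH3, O2 (1 atm), THF, rt; PPh3; then CSA (cat.), CH2Cl2, 0 °C → rt
Reagents that add atoms: dioxygen, O=O
Why: Mukaiyama hydration (hydrogen-atom transfer, Markovnikov) converts the only alkene into the tertiary alcohol. Under acid this alcohol opens the epoxy ketone 5-exo at C3, the carbon beta to the ketone, in a trans-diaxial (Fürst–Plattner) geometry with inversion; this closes the tetrahydrofuran of the 6-oxabicyclo[3.2.1]octane and leaves C2–OH anti to the new C3–O4 bond. The tert-butyl ester resists lactonisation by the 1,3-diaxial C2 hydroxyl.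

Step 6
Reactants: 9 bicyclic ether hydroxy ketone
Product: 10 vinyl diol
Conditions: CH2=CHMgBr (3 equiv), CeCl3, THF, −78 °C
Reagents that add atoms: vinylmagnesium bromide, C=C[Mg]Br
Why: Organocerium 1,2-addition to the C1 ketone is much faster than attack on the hindered tert-butyl ester and avoids enolisation. The face of C1 under the O4–C5 bridge is blocked by the endo methyl group, so vinyl enters from the open exo face; the new hydroxyl points to the ether bridge and the vinyl group is cis to the CH2CO2tBu arm on C7.

Step 7
Reactants: 10 vinyl diol
Product: 11 ketol
Conditions: (COCl)2, DMSO, CH2Cl2, −78 °C; Et3N, −78 → 0 °C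
Reagents that add atoms: none
Why: Swern oxidation of the only secondary alcohol gives the C2 ketone; the tertiary allylic alcohol cannot be oxidised. The cold, brief basic stage avoids acyloin rearrangement of the ketol, and C3–H is a bridgehead hydrogen that cannot epimerise.

Step 8
Reactants: 11 ketol
Product: 12 bis-silyl ether ester
Conditions: TESOTf, 2,6-lutidine, CH2Cl2, 0 °C
Reagents that add atoms: triethylsilyl trifluoromethanesulfonate, CC[Si](CC)(CC)OS(=O)(=O)C(F)(F)F
Why: Silylation of the tertiary C1 hydroxyl secures the alpha-ketol against rearrangement and removes the last acidic O–H before enolate chemistry.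

Step 9
Reactants: 12 bis-silyl ether ester
Product: 15 acrylate–vinyl metathesis precursor, via Mannich base 13 (not isolated), via methiodide 14 (not isolated)
Conditions: LDA, THF, −78 °C; CH2=NMe2+ I−, −78 °C → rt; then MeI, CH2Cl2, rt; then DBU, rt
Reagents that add atoms: N,N-dimethylmethyleneiminium iodide (Eschenmoser's salt), C=[N+](C)C.[I-]
Why: Alpha-methylenation of the ester by an enolate Mannich reaction, quaternisation and E1cB loss of trimethylamine. The ester CH2 is the only acidic C–H (C1 is quaternary, C3–H is a bridgehead hydrogen), and at −78 °C the beta-silyloxy ester enolate does not expel silanolate.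

Step 10
Reactants: 15 acrylate–vinyl metathesis precursor
Product: 16 bis-silylated cage tert-butyl ester
Conditions: second-generation Hoveyda–Grubbs catalyst (10 mol%), toluene (2 mM), 100 °C, argon purge
Reagents that add atoms: none
Why: The ruthenium alkylidene loads on the monosubstituted vinyl group at C1, adds to the 1,1-disubstituted acrylate on C7 to give a ruthenacyclobutane, and cycloreversion forms the C8=C9 bond and a ruthenium methylidene that carries the chain with loss of ethylene. The closest known reaction types are ring-closing metathesis to bridged bicycloalkenes and ring-closing metathesis of alpha-substituted acrylates to cyclic trisubstituted enoates. One ring is closed, a cyclohexene (C7–C8=C9–C1–C2–C3), by bridging the 1,4-positions of the existing carbocycle, which creates the bicyclo[2.2.2]octene and requires that carbocycle to sit as a boat with both arms in flagpole positions. In the chair form of 15 the C1 silyloxy group would lie under the ring against the endo methyl group of the ether bridge, so the boat, in which this group swings outward and the vinyl group becomes a flagpole, should be well populated. No stereocentre is formed; the 1,4-cis relationship of the arms was fixed in steps 2 and 6. Chemoselectivity is secured by the substrate: only two alkenes are present, because the isopropenyl group was hydrated in step 5 and the C3 side chain is introduced only after this step. High dilution disfavours oligomers and removal of ethylene makes the closure irreversible; the product alkene is trisubstituted, conjugated and flanked by two fully substituted carbons and should not re-enter metathesis.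

Step 11
Reactants: 16 bis-silylated cage tert-butyl ester
Product: 17 C3 bromide
Conditions: NBS, AIBN (cat.), BaCO3, PhCF3, 80 °C
Reagents that add atoms: N-bromosuccinimide, O=C1CCC(=O)N1Br
Why: Radical bromination of a captodative C–H bond (Wohl–Ziegler conditions, as in the Ferrier photobromination of C–H bonds flanked by a ring oxygen and a carbonyl). C3–H is the only such bond and every allylic position is quaternary; the pyramidal bridgehead radical is trapped with retention, which the cage enforces. The bromide cannot ionise or eliminate because C3 cannot become planar and has no beta-hydrogen.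

Step 12
Reactants: 17 C3 bromide
Product: 18 C3 allyl cage ester
Conditions: CH2=CHCH2SnBu3 (3 equiv), AIBN (cat.), benzene, 80 °C
Reagents that add atoms: allyltributylstannane, C=CC[Sn](CCCC)(CCCC)CCCC
Why: Keck radical allylation: the tin radical abstracts bromine, the alpha-oxy, alpha-keto bridgehead radical adds to the allylstannane and beta-scission returns the tin radical. The configuration at C3 is fixed by the cage, and a radical is used because the planar enolate that an ionic alkylation would need is not accessible at this carbon.

Step 13
Reactants: 18 C3 allyl cage ester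
Product: 19 C3 prenyl cage ester
Conditions: 2-methylbut-2-ene (excess), second-generation Grubbs catalyst (5 mol%), CH2Cl2, 40 °C
Reagents that add atoms: 2-methylbut-2-ene, CC=C(C)C
Why: Cross-metathesis of the terminal allyl group with excess 2-methylbut-2-ene turns allyl into prenyl. The cage enoate, trisubstituted, electron-poor and flanked by two quaternary carbons, stays untouched.

Step 14
Reactants: 19 C3 prenyl cage ester
Product: 21 cage carboxylic acid, via trimethylsilyl ester 20 (not isolated)
Conditions: TMSOTf, 2,6-lutidine, CH2Cl2, 0 °C; aq. buffer (pH 5)
Reagents that add atoms: none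
Why: Silyl triflate cleavage of the tert-butyl ester: silylation of the carbonyl oxygen, loss of the tert-butyl cation as isobutene and hydrolysis of the silyl ester on work-up. This avoids hydroxide on a very hindered ester and protic acid on the prenyl group and the silyl ethers.

Step 15
Reactants: 22 2,6-dimethoxy-1,4-benzoquinone
Product: 23 2-hydroxy-6-methoxy-1,4-benzoquinone
Conditions: NaOH (1.05 equiv), THF/H2O, 0 °C; then HCl
Reagents that add atoms: sodium hydroxide, [Na+].[OH-]
Why: Addition–elimination of hydroxide on a vinylogous ester. The hydroxyquinone formed is deprotonated to a vinylogous carboxylate, which protects the second methoxy group from substitution.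

Step 16
Reactants: 23 2-hydroxy-6-methoxy-1,4-benzoquinone
Product: 24 methoxy pyranoquinone
Conditions: 3-methylbut-2-enal, pyridine, 100 °C
Reagents that add atoms: 3-methylbut-2-enal, CC(C)=CC=O
Why: Knoevenagel condensation at the nucleophilic carbon next to the hydroxyl followed by oxa-6π electrocyclisation (formal [3+3] annulation) builds the 2,2-dimethyl-2H-pyran on the hydroxyl oxygen. The para-quinone isomer is the thermodynamically preferred product.

Step 17
Reactants: 24 methoxy pyranoquinone
Product: 25 hydroxy pyranoquinone
Conditions: NaOH, MeOH/H2O, rt; then HCl
Reagents that add atoms: sodium hydroxide, [Na+].[OH-]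
Why: Saponification of the remaining vinylogous methyl ester; attack at the methoxy-bearing carbon next to CH is easier than at the fully substituted ring-fusion carbon, where opening would in any case be reversible.

Step 18
Reactants: 25 hydroxy pyranoquinone
Product: 26 prenylated hydroxyquinone
Conditions: LiH, DMSO, rt; prenyl bromide, rt
Reagents that add atoms: 1-bromo-3-methylbut-2-ene, CC(C)=CCBr
Why: C-Alkylation of the ambident hydroxyquinone anion with an allylic bromide, the classical entry to 3-prenyl-2-hydroxyquinones. The lithium salt in DMSO favours carbon, and only one ring carbon is free.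

Step 19
Reactants: 21 cage carboxylic acid; 26 prenylated hydroxyquinone
Product: 28 acyloxyquinone, via acid chloride 27 (not isolated)
Conditions: 1-chloro-N,N,2-trimethylprop-1-en-1-amine, CH2Cl2, 0 °C → rt; then 26, Et3N, DMAP (cat.), 0 °C → rt
Reagents that add atoms: none
Why: The hindered acid is converted into its chloride under neutral conditions with the alpha-chloroenamine (Ghosez's reagent), and the hydroxyquinone, a vinylogous carboxylic acid with a single OH, is O-acylated under DMAP catalysis. The silyl ether on C7 prevents beta-lactone formation.

Step 20
Reactants: 28 acyloxyquinone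
Product: 30 target CNP0222516.1, via diol acyloxyquinone 29 (not isolated)
Conditions: HF·pyridine, pyridine, THF, 0 °C → rt; then CSA (cat.), CH2Cl2, rt
Reagents that add atoms: none
Why: Fluoride removes both triethylsilyl groups, and the freed C7 hydroxyl, held over the acyloxy-bearing quinone carbon, adds in a 6-exo-trig oxa-Michael reaction to close the 1,3-dioxan-4-one; the enol then tautomerises to the CH(prenyl) ketone. Aromatisation cannot occur because the attacked carbon has no hydrogen. Both new centres are set under equilibrating conditions (reversible oxa-Michael addition for the spiro carbon, enolisation for the CH) and should settle in the assumed thermodynamic configuration.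

## Compound list

1 | 1,4-benzoquinone | O=C1C=CC(=O)C=C1 | starting material
2 | tert-butyl acetate | CC(=O)OC(C)(C)C | starting material
3 | tert-butyl 2-(1-hydroxy-4-oxocyclohexa-2,5-dien-1-yl)acetate | O=C1C=CC(O)(CC(=O)OC(C)(C)C)C=C1 | intermediate
4 | isopropenylboronic acid pinacol ester | CC(=C)B1OC(C)(C)C(C)(C)O1 | starting material
5 | tert-butyl 2-[(1S,6S)-1-hydroxy-4-oxo-6-(prop-1-en-2-yl)cyclohex-2-en-1-yl]acetate (OH cis to isopropenyl) | O=C1C=C[C@@](O)(CC(=O)OC(C)(C)C)[C@H](C(C)=C)C1 | intermediate
6 | tert-butyl 2-[(1S,6S)-4-oxo-6-(prop-1-en-2-yl)-1-(triethylsilyloxy)cyclohex-2-en-1-yl]acetate | O=C1C=C[C@@](O[Si](CC)(CC)CC)(CC(=O)OC(C)(C)C)[C@H](C(C)=C)C1 | intermediate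
7 | epoxy ketone: C2–C3 epoxide of 6, oxirane oxygen trans to the silyloxy and isopropenyl groups | O=C1[C@H]2O[C@H]2[C@@](O[Si](CC)(CC)CC)(CC(=O)OC(C)(C)C)[C@H](C(C)=C)C1 | intermediate
8 | tertiary alcohol: 7 with the isopropenyl group hydrated to C(CH3)2OH | O=C1[C@H]2O[C@H]2[C@@](O[Si](CC)(CC)CC)(CC(=O)OC(C)(C)C)[C@H](C(C)(C)O)C1 | intermediate
9 | bicyclic ether hydroxy ketone: 6-oxabicyclo[3.2.1]octane with C1 ketone, C2–OH anti to the C3–O4 bond, C7 bearing OSiEt3 (on the ether-bridge side) and CH2CO2tBu | O=C1[C@@H](O)[C@@H]2OC(C)(C)[C@H](C1)[C@]2(O[Si](CC)(CC)CC)CC(=O)OC(C)(C)C | intermediate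
10 | vinyl diol: 9 with vinyl added to C1; C1–OH on the ether-bridge side, vinyl cis to the CH2CO2tBu arm | C=C[C@@]1(O)[C@@H](O)[C@@H]2OC(C)(C)[C@H](C1)[C@]2(O[Si](CC)(CC)CC)CC(=O)OC(C)(C)C | intermediate
11 | ketol: 10 with C2 oxidised to the ketone | C=C[C@@]1(O)C(=O)[C@@H]2OC(C)(C)[C@H](C1)[C@]2(O[Si](CC)(CC)CC)CC(=O)OC(C)(C)C | intermediate
12 | bis-silyl ether ester: C1 triethylsilyl ether of 11 | C=C[C@@]1(O[Si](CC)(CC)CC)C(=O)[C@@H]2OC(C)(C)[C@H](C1)[C@]2(O[Si](CC)(CC)CC)CC(=O)OC(C)(C)C | intermediate
13 | Mannich base: 12 with CH2N(CH3)2 on the ester alpha-carbon (both epimers) | C=C[C@@]1(O[Si](CC)(CC)CC)C(=O)[C@@H]2OC(C)(C)[C@H](C1)[C@]2(O[Si](CC)(CC)CC)C(CN(C)C)C(=O)OC(C)(C)C | intermediate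
14 | methiodide of 13 (trimethylammonium iodide) | C=C[C@@]1(O[Si](CC)(CC)CC)C(=O)[C@@H]2OC(C)(C)[C@H](C1)[C@]2(O[Si](CC)(CC)CC)C(C[N+](C)(C)C)C(=O)OC(C)(C)C.[I-] | intermediate
15 | metathesis precursor: 6-oxabicyclo[3.2.1]octanone with tert-butyl acrylate (attached through its alpha-carbon) and OSiEt3 on C7, vinyl and OSiEt3 on C1, C2 ketone, C3–H | C=C[C@@]1(O[Si](CC)(CC)CC)C(=O)[C@@H]2OC(C)(C)[C@H](C1)[C@]2(O[Si](CC)(CC)CC)C(=C)C(=O)OC(C)(C)C | intermediate
16 | tert-butyl 5,5-dimethyl-2-oxo-1,7-bis(triethylsilyloxy)-4-oxatricyclo[4.3.1.0(3,7)]dec-8-ene-8-carboxylate (C3–H) | CC(C)(C)OC(=O)C1=C[C@]3(O[Si](CC)(CC)CC)C[C@H]4C(C)(C)O[C@@H](C3=O)[C@@]14O[Si](CC)(CC)CC | intermediate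
17 | 3-bromo derivative of 16 | CC(C)(C)OC(=O)C1=C[C@]3(O[Si](CC)(CC)CC)C[C@H]4C(C)(C)O[C@@](Br)(C3=O)[C@@]14O[Si](CC)(CC)CC | intermediate
18 | 3-allyl derivative of 16 | CC(C)(C)OC(=O)C1=C[C@]3(O[Si](CC)(CC)CC)C[C@H]4C(C)(C)O[C@@](CC=C)(C3=O)[C@@]14O[Si](CC)(CC)CC | intermediate
19 | 3-(3-methylbut-2-enyl) derivative of 16 | CC(C)(C)OC(=O)C1=C[C@]3(O[Si](CC)(CC)CC)C[C@H]4C(C)(C)O[C@@](CC=C(C)C)(C3=O)[C@@]14O[Si](CC)(CC)CC | intermediate
20 | trimethylsilyl ester corresponding to 19 | C[Si](C)(C)OC(=O)C1=C[C@]3(O[Si](CC)(CC)CC)C[C@H]4C(C)(C)O[C@@](CC=C(C)C)(C3=O)[C@@]14O[Si](CC)(CC)CC | intermediate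
21 | cage carboxylic acid (free acid of 19) | OC(=O)C1=C[C@]3(O[Si](CC)(CC)CC)C[C@H]4C(C)(C)O[C@@](CC=C(C)C)(C3=O)[C@@]14O[Si](CC)(CC)CC | intermediate
22 | 2,6-dimethoxy-1,4-benzoquinone | COC1=CC(=O)C=C(OC)C1=O | starting material
23 | 2-hydroxy-6-methoxy-1,4-benzoquinone | COC1=CC(=O)C=C(O)C1=O | intermediate
24 | 7-methoxy-2,2-dimethyl-2H-chromene-5,8-dione | COC1=CC(=O)C2=C(OC(C)(C)C=C2)C1=O | intermediate
25 | 7-hydroxy-2,2-dimethyl-2H-chromene-5,8-dione | OC1=CC(=O)C2=C(OC(C)(C)C=C2)C1=O | intermediate
26 | 7-hydroxy-2,2-dimethyl-6-(3-methylbut-2-en-1-yl)-2H-chromene-5,8-dione | CC(C)=CCC1=C(O)C(=O)C2=C(C=CC(C)(C)O2)C1=O | intermediate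
27 | acid chloride of 21 | ClC(=O)C1=C[C@]3(O[Si](CC)(CC)CC)C[C@H]4C(C)(C)O[C@@](CC=C(C)C)(C3=O)[C@@]14O[Si](CC)(CC)CC | intermediate
28 | acyloxyquinone: ester of acid 21 with the 7-hydroxyl of 26 | CC(C)=CCC1=C(OC(=O)C3=C[C@]4(O[Si](CC)(CC)CC)C[C@H]5C(C)(C)O[C@@](CC=C(C)C)(C4=O)[C@@]35O[Si](CC)(CC)CC)C(=O)C2=C(C=CC(C)(C)O2)C1=O | intermediate
29 | diol acyloxyquinone: 28 with free C1–OH and C7–OH | CC(C)=CCC1=C(OC(=O)C3=C[C@]4(O)C[C@H]5C(C)(C)O[C@@](CC=C(C)C)(C4=O)[C@@]35O)C(=O)C2=C(C=CC(C)(C)O2)C1=O | intermediate
30 | CNP0222516.1 | CC(C)=CC[C@H]1C(=O)C2=C(OC(C)(C)C=C2)C(=O)[C@@]12OC(=O)C1=C[C@]3(O)C[C@H]4C(C)(C)O[C@@](CC=C(C)C)(C3=O)[C@@]14O2 | target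

## Step count and least certain steps

Total step count: 20. Longest linear sequence: 16 (steps 1–14, 19, 20); the quinone branch (steps 15–18) joins in step 19.

**Step 10 (key step).** Turnover may be slow, because both alkenes sit on fully substituted silyloxy carbons and the closure needs the boat; catalyst decay would then lead to alkene isomerisation or dimerisation through the vinyl group. Fallback: set out from 12 and form the same C8=C9 bond by an aldol condensation. Ozonolysis of the vinyl group (O3, then PPh3) gives the C1 aldehyde F1. LiN(SiMe3)2 then generates the ester enolate, which adds across the ring to the non-enolisable aldehyde and gives the bicyclic aldol adduct F2. Dehydration (MsCl, Et3N, then DBU) returns to the route at 16.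

**Step 2.** Facial selectivity may be poor if the hydroxyl does not steer the rhodium alkenyl species to its own face, and a second addition to the remaining enone may compete.

**Step 11.** Hydrogen abstraction may also occur at the silyl ethyl groups or at C6–H and C10–H, and traces of HBr may cleave a silyl ether. Fallback: an ionic one-step alternative from 16. LiTMP (lithium 2,2,6,6-tetramethylpiperidide) removes C3–H, which lies nearly parallel to the carbonyl pi system, to give the pyramidal C3-lithio species F3. O-Alkylation would need a bridgehead enol ether and is excluded, so prenyl bromide can only alkylate at carbon, which returns to the route at 19 and saves steps 12 and 13. This variant is less precedented, because the carbanion cannot flatten.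

**Step 19.** Acylation may be slow, since a weak vinylogous-carboxylate nucleophile meets a very hindered acid chloride; hydrolysis or beta-lactone formation with loss of the C7 silyl group could then take over. Fallback: reverse the roles. From 26, (COCl)2 with catalytic DMF gives the chloroquinone F4 (vinylogous acid chloride). The cesium carboxylate of 21 (Cs2CO3, DMF) then displaces chloride by addition–elimination and returns to the route at 28.

**Step 20.** Ring closure may be incomplete, or may stop at a kinetic mixture of spiro and CH epimers, or acyl transfer may open the vinylogous anhydride. Fallback: close the dioxanone from the other oxygen. From 28, after desilylation, Cs2CO3 drives addition of the C7 alkoxide and loss of the carboxylate, which gives the ether-linked alkoxyquinone acid F5. Acid catalysis (CSA, toluene) then adds the carboxylic acid to the vinylogous ester carbon and the sequence returns to the route at 30.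

## Further compounds

F1 | step 10 | C1 aldehyde from 12 (formyl in place of vinyl) | O=C[C@@]1(O[Si](CC)(CC)CC)C(=O)[C@@H]2OC(C)(C)[C@H](C1)[C@]2(O[Si](CC)(CC)CC)CC(=O)OC(C)(C)C
F2 | step 10 | aldol adduct: 9-hydroxy-8,9-dihydro derivative of 16 (both new centres unassigned) | CC(C)(C)OC(=O)C1C(O)[C@]3(O[Si](CC)(CC)CC)C[C@H]4C(C)(C)O[C@@H](C3=O)[C@@]14O[Si](CC)(CC)CC
F3 | step 11 | C3-lithio derivative of 16 (pyramidal bridgehead enolate) | CC(C)(C)OC(=O)C1=C[C@]3(O[Si](CC)(CC)CC)C[C@H]4C(C)(C)O[C@@]([Li])(C3=O)[C@@]14O[Si](CC)(CC)CC
F4 | step 19 | 7-chloro-2,2-dimethyl-6-(3-methylbut-2-en-1-yl)-2H-chromene-5,8-dione | CC(C)=CCC1=C(Cl)C(=O)C2=C(C=CC(C)(C)O2)C1=O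
F5 | step 20 | alkoxyquinone acid: C7–O ether of the quinone with free C8 carboxylic acid and free C1–OH | OC(=O)C1=C[C@]3(O)C[C@H]4C(C)(C)O[C@@](CC=C(C)C)(C3=O)[C@@]14OC5=C(CC=C(C)C)C(=O)C6=C(OC(C)(C)C=C6)C5=O
A1 | alternative 1 | sulfonyl cage bis(tert-butyldimethylsilyl) ether: methyl ester with phenylsulfonyl on C2 and hydrogen on C3 | COC(=O)C1=C[C@]3(O[Si](C)(C)C(C)(C)C)C[C@H]4C(C)(C)O[C@@H]([C@@H]3S(=O)(=O)c5ccccc5)[C@@]14O[Si](C)(C)C(C)(C)C
A2 | alternative 2 | bis(triethylsilyl) cage methyl ester with prenyl on C3 | COC(=O)C1=C[C@]3(O[Si](CC)(CC)CC)C[C@H]4C(C)(C)O[C@@](CC=C(C)C)(C3=O)[C@@]14O[Si](CC)(CC)CC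
A3 | alternative 3 | cage methyl ester with prenyl on C3, C1 triethylsilyl ether and free C7 hydroxyl | COC(=O)C1=C[C@]3(O[Si](CC)(CC)CC)C[C@H]4C(C)(C)O[C@@](CC=C(C)C)(C3=O)[C@@]14O
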